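At late times the question about this flask is how much nucleophile the reacted electrophile has used, and in which form.

| flask | electrophile | nucleophile | protic impurity | remark | time |
|---|---|---|---|---|---|
| beta | 1 M | 3 M | 0.020 M | the very flask that is asked about, followed so far |  |
| flask | 1.0 M | 3.00 M | 0.0200 M |  | 40 min |

- beta (time / min: electrophile / %, target / %): 0.833: 92, 3; 1.50: 88, 14; 2.50: 82, 18; 3.00: 78, 22

(scatter of a reading: 1.5 percentage points)

* part of the electrophile that has reacted at 40 min
* share of the unused nucleophile that is free and not bound as protonated nucleophile, at 40 min

- the numbers in the tables scatter with a standard deviation of 1.5 percentage points
- the earlier runs do not show how much of nucleophile is bound; that part of a forecast is a guess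

Read as plain first-order decay, the reading of electrophile at 78% at 3.00 min in this flask gives 0.0828 min⁻¹. That reads as a half-life of 8.37 min, shorter than the 40 min asked about, so two chemists argue about the late state.

The first counts one nucleophile per electrophile and treats the protic impurity as the binder. The forecast is hers: 91% reacted (83% to 96%) and 98% free (60% to 99.5%), since “The impurity can bind at most 0.02 M, so about 99% is free”.

The second holds, as a guess the readings cannot test, that each reacted electrophile sets acid free, which ties up a second nucleophile. His rule is the end share, the free share of unused nucleophile at full conversion on that count of one nucleophile used and one bound per electrophile: c(nucleophile) minus two c(electrophile), over c(nucleophile) minus c(electrophile), taken as charged. In this flask it is 50.0%, and he expects the share at 40 min to stand somewhat above it, with some electrophile unreacted.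

The flask gives 92.0% reacted and 62.6% free. The forecast's conversion stands, but the share goes to the second view, above the end share.

    electrophile + nucleophile → acid set free + target (k = 0.0298 L mol⁻¹ min⁻¹)
    nucleophile + acid set free ⇌ protonated nucleophile, settled at all times (K = 131 L mol⁻¹)
    nucleophile + protic impurity → quenched reagent (k = 2.95 L mol⁻¹ min⁻¹)
    electrophile + target → side product (k = 0.0189 L mol⁻¹ min⁻¹)

The first view has its region early: at 4.00 min, with 28.2% of the electrophile used, 90.0% of the unused nucleophile was free, more than at 40 min. This flask is not at rest at 40 min. By 400 min its electrophile goes from 8.04% to 0%, target from 70.8% to 74.7%, side product from 21.1% to 25.3%. The free share falls to 58.8%, still above the end share.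

With 0.60 M of electrophile, the end share is 75.0%. That neighbour flask gives 78.5% free at 94.5% reacted.

All runs were computed from invented constants, noise included.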